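**Retrosynthetic overview**

- The target is the p-quinone methide (C4=O, exocyclic C1=Cα) of a 3-aryl γ-lactone fused across C1–C2 of a 7,8-dihydroxydibenzofuran. It is taken back by O-demethylation, dehydrogenation (O4–H and lactone Cα–H), the Cα–aryl bond (enolate arylation) and the lactone C–O bond to a dibenzofuran-1-ylacetic ester.
- Feature that carries the strategy: in that reduced form the central carbocycle (ring C: C1, C2, C3, C4, C4a, C9b) is a fully substituted phenol with OH on C4 (next to furan carbon C4a), phenyl on C3, oxygen on C2 and the CH2CO2Me arm on C1. This is the 1,3-dioxygenated pattern that a vinylketene and an ynol ether assemble.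
- Key disconnection: C9b–C1, C1–C2, C3–C4 and C4–C4a, giving a benzofuran-3-yl α-diazoketone with the acetate arm on the diazo carbon, and triisopropylsilyloxy(phenyl)acetylene.
- The diazoketone comes from 2-hydroxy-4,5-dimethoxybenzaldehyde (benzofuran-3-carboxylate, acid chloride, zinc homoenolate acylation, deacylative diazo transfer). The alkyne comes from ethyl benzoate through its ynolate.
- Ring order: ring A (dimethoxybenzene) is bought, furan ring B is closed in step 1, carbocycle C in step 7, lactone ring D in step 8.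

Key step: step 7

Remark on the chemistry: the target has no stereocentre and is taken as the quinone-methide tautomer drawn. Intermediates 3, 10, 17, 19 and 24 are racemic (3 as a diastereomer mixture) and their stereocentres disappear later.

**Route**

Step 1
Reactants: 1 2-hydroxy-4,5-dimethoxybenzaldehyde; 2 ethyl diazoacetate
Product: 4 ethyl 5,6-dimethoxy-1-benzofuran-3-carboxylate, via ethyl 2-hydroxy-5,6-dimethoxy-2,3-dihydro-1-benzofuran-3-carboxylate 3 (not isolated)
Conditions: HBF4·OEt2 (10 mol %), CH2Cl2, rt; then conc. H2SO4, 0 °C → rt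
Reagents that add atoms: none
Why: Acid-catalysed aldehyde–diazoacetate homologation with 1,2-aryl shift (aryl-shift variant of the Roskamp reaction) should give the 2-aryl-3-hydroxyacrylate, which closes through the phenol oxygen to hemiacetal 3 and is dehydrated to the benzofuran, the phenol oxygen becoming O1 so that the methoxy groups end at C5 and C6.

Step 2
Reactants: 4 ethyl 5,6-dimethoxy-1-benzofuran-3-carboxylate
Product: 5 5,6-dimethoxy-1-benzofuran-3-carboxylic acid
Conditions: LiOH, THF/MeOH/H2O, 50 °C; then aq. HCl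
Reagents that add atoms: lithium hydroxide, [Li+].[OH-]
Why: Ester saponification, to which the benzofuran and the aryl methyl ethers are inert.

Step 3
Reactants: 5 5,6-dimethoxy-1-benzofuran-3-carboxylic acid
Product: 6 5,6-dimethoxy-1-benzofuran-3-carbonyl chloride
Conditions: (COCl)2, DMF (cat.), CH2Cl2, 0 °C → rt; evaporate
Reagents that add atoms: oxalyl chloride, ClC(=O)C(=O)Cl
Why: Acid chloride formation through the Vilsmeier-type chloroiminium species under conditions mild enough for the electron-rich benzofuran.

Step 4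
Reactants: 6 5,6-dimethoxy-1-benzofuran-3-carbonyl chloride; 7 methyl 3-iodopropanoate
Product: 9 methyl 4-(5,6-dimethoxy-1-benzofuran-3-yl)-4-oxobutanoate, via (3-methoxy-3-oxopropyl)zinc iodide 8 (not isolated)
Conditions: 7, Zn(Cu), toluene/N,N-dimethylacetamide, 60 °C; then 6, Pd(PPh3)4 (5 mol %), rt
Reagents that add atoms: zinc, [Zn] (held only in intermediate 8, not in 9)
Why: Zinc insertion into the C–I bond gives the ester-chelated zinc homoenolate 8, which couples with the acid chloride under zerovalent palladium catalysis (Negishi-type acylation) without adding to the ketone formed or to its own ester.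

Step 5
Reactants: 9 methyl 4-(5,6-dimethoxy-1-benzofuran-3-yl)-4-oxobutanoate
Product: 11 methyl 3-diazo-4-(5,6-dimethoxy-1-benzofuran-3-yl)-4-oxobutanoate, via trifluoroacetyl diketone 10 (not isolated)
Conditions: LiN(SiMe3)2, THF, −78 °C; CF3CO2CH2CF3, −78 °C; aq. HCl work-up; then MsN3, Et3N, H2O (1 equiv), MeCN, rt
Reagents that add atoms: methanesulfonyl azide, CS(=O)(=O)N=[N+]=[N-]; 2,2,2-trifluoroethyl trifluoroacetate, FC(F)(F)COC(=O)C(F)(F)F (its CF3CO group is held only in intermediate 10)
Why: Detrifluoroacetylative (Regitz-type deacylative) diazo transfer, in which the ketone α-CH2, far more acidic than the ester α-CH2, should be enolised and trifluoroacetylated selectively and the sulfonyl azide then delivers N2 with loss of the trifluoroacetyl group.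

Step 6
Reactants: 12 ethyl benzoate
Product: 15 triisopropyl(phenylethynyloxy)silane, via lithium 2,2-dibromo-1-phenylethenolate 13 (not isolated), via lithium 2-phenylethynolate 14 (not isolated)
Conditions: CH2Br2, lithium 2,2,6,6-tetramethylpiperidide, THF, −78 °C; LiN(SiMe3)2; n-BuLi, −78 °C → rt; i-Pr3SiCl, −78 °C → rt
Reagents that add atoms: dibromomethane, BrCBr; triisopropylsilyl chloride, CC(C)[Si](Cl)(C(C)C)C(C)C; lithium bis(trimethylsilyl)amide, [Li+].C[Si](C)(C)[N-][Si](C)(C)C (lithium of intermediates 13 and 14 only)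
Why: Kowalski ester homologation chemistry, in which dibromomethyllithium adds to the ester, dibromo enolate 13 undergoes Br–Li exchange and 1,2-phenyl shift to ynolate 14, and the bulky silyl chloride traps the ynolate on oxygen.

Step 7
Reactants: 11 methyl 3-diazo-4-(5,6-dimethoxy-1-benzofuran-3-yl)-4-oxobutanoate; 15 triisopropyl(phenylethynyloxy)silane
Product: 20 methyl 2-[4-hydroxy-7,8-dimethoxy-3-phenyl-2-(triisopropylsilyloxy)dibenzofuran-1-yl]acetate, via aryl(alkyl)ketene 16 (not isolated), via cyclobutenone 17 (not isolated), via dienylketene 18 (not isolated), via cyclohexadienone 19 (not isolated)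
Conditions: 15 (1.5 equiv), hν (300 nm, Pyrex), degassed ClCH2CH2Cl, rt; then 80 °C
Reagents that add atoms: none
Why: Irradiation expels N2 and the electron-rich benzofuran-3-yl group migrates from the carbonyl carbon to the diazo carbon (photochemical Wolff rearrangement, bond C9b–C1) to give ketene 16, which adds [2+2] to the ynol ether (bonds C1–C2 and C3–C4) to give cyclobutenone 17; on heating, 4π electrocyclic opening gives dienylketene 18 and 6π electrocyclisation onto benzofuran C2 (bond C4–C4a) gives dienone 19, which tautomerises to phenol 20. The closest known reaction is the Danheiser benzannulation in its diazoketone form, which has been run with siloxyalkynes and with heteroaryl diazoketones. Ring C is closed by the thermal 6π electrocyclisation of the ketene carbon onto the furan C2=C3 bond, C2 being the only position that can rearomatise because C3a is a ring-fusion carbon. No stereocentre remains in 20, those of 17 and 19 being lost on ring opening and tautomerisation. Two selectivities are needed: the [2+2] regiochemistry, secured by the polarisation of the ynol ether whose phenyl-bearing carbon attacks the ketene carbonyl carbon so that phenyl ends at C3 between the new hydroxyl (C4) and the silyloxy group (C2), and Wolff rearrangement ahead of 1,2-hydrogen shift of the carbene, favoured by the migratory aptitude of the heteroaryl group and by the poor hydride-donor character of a CH2 that is α to an ester. An excess of the ketenophilic siloxyalkyne should intercept the ketene before it dimerises.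

Step 8
Reactants: 20 methyl 2-[4-hydroxy-7,8-dimethoxy-3-phenyl-2-(triisopropylsilyloxy)dibenzofuran-1-yl]acetate
Product: 22 2-O-lactone of 2-(2,4-dihydroxy-7,8-dimethoxy-3-phenyldibenzofuran-1-yl)acetic acid (4-OH free), via diol ester 21 (not isolated)
Conditions: Bu4NF, AcOH, THF, 0 °C; then TsOH·H2O (cat.), toluene, 80 °C
Reagents that add atoms: none
Why: Fluoride cleaves the aryl silyl ether and acid-catalysed transesterification of the freed 2-hydroxyl onto the neighbouring acetate arm closes the five-membered lactone (ring D), the 4-hydroxyl being too remote to compete.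

Step 9
Reactants: 22 2-O-lactone of 2-(2,4-dihydroxy-7,8-dimethoxy-3-phenyldibenzofuran-1-yl)acetic acid; 23 4-bromoanisole
Product: 24 2-O-lactone of 2-(2,4-dihydroxy-7,8-dimethoxy-3-phenyldibenzofuran-1-yl)-2-(4-methoxyphenyl)acetic acid (racemic)
Conditions: Pd2(dba)3 (2.5 mol %), XPhos (10 mol %), K3PO4 (3 equiv), degassed 1,4-dioxane, 80 °C; AcOH quench under Ar
Reagents that add atoms: none
Why: Palladium-catalysed α-arylation of the lactone enolate (Buchwald–Hartwig-type enolate arylation, as for oxindoles and aryl acetates), in which the benzofuranone α-CH2 is acidic enough for K3PO4, the hindered 4-phenoxide is a poor partner for C–O coupling, and the new stereocentre forms racemic and is destroyed in step 10.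

Step 10
Reactants: 24 2-O-lactone of 2-(2,4-dihydroxy-7,8-dimethoxy-3-phenyldibenzofuran-1-yl)-2-(4-methoxyphenyl)acetic acid
Product: 25 tri-O-methyl ether of the target (quinone methide with C4=O and exocyclic C1=C(4-methoxyphenyl) inside the butenolide)
Conditions: DDQ (1.05 equiv), CH2Cl2, 0 °C → rt
Reagents that add atoms: none
Why: DDQ dehydrogenation of a p-hydroxybenzylic C–H, where hydride loss from the doubly benzylic lactone α-carbon para to the 4-hydroxyl and loss of the phenol proton should give the fully substituted, push–pull stabilised p-quinone methide.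

Step 11
Reactants: 25 tri-O-methyl ether of the target
Product: 26 target CNP0139113.0 (7,8-dihydroxy quinone methide lactone bearing 3-phenyl and 4-hydroxyphenyl groups)
Conditions: BBr3 (6 equiv), CH2Cl2, −78 °C → rt; then H2O
Reagents that add atoms: none
Why: Lewis-acid ether cleavage with BBr3 should remove the three aryl methyl ethers (the anisyl ether being activated by conjugation with the dienone), while the lactone and the tetrasubstituted quinone methide, which has no free electrophilic terminus, should survive to the aqueous work-up.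

**Compound list**

1 | 2-hydroxy-4,5-dimethoxybenzaldehyde | O=Cc1cc(OC)c(OC)cc1O | starting material
2 | ethyl diazoacetate | CCOC(=O)C=[N+]=[N-] | starting material
3 | ethyl 2-hydroxy-5,6-dimethoxy-2,3-dihydro-1-benzofuran-3-carboxylate (racemic diastereomer mixture) | CCOC(=O)C1C(O)Oc2cc(OC)c(OC)cc21 | intermediate
4 | ethyl 5,6-dimethoxy-1-benzofuran-3-carboxylate | CCOC(=O)c1coc2cc(OC)c(OC)cc12 | intermediate
5 | 5,6-dimethoxy-1-benzofuran-3-carboxylic acid | OC(=O)c1coc2cc(OC)c(OC)cc12 | intermediate
6 | 5,6-dimethoxy-1-benzofuran-3-carbonyl chloride | ClC(=O)c1coc2cc(OC)c(OC)cc12 | intermediate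
7 | methyl 3-iodopropanoate | COC(=O)CCI | starting material
8 | (3-methoxy-3-oxopropyl)zinc iodide | COC(=O)CC[Zn]I | intermediate
9 | methyl 4-(5,6-dimethoxy-1-benzofuran-3-yl)-4-oxobutanoate | COC(=O)CCC(=O)c1coc2cc(OC)c(OC)cc12 | intermediate
10 | methyl 3-(5,6-dimethoxy-1-benzofuran-3-carbonyl)-5,5,5-trifluoro-4-oxopentanoate (racemic, largely enolised) | COC(=O)CC(C(=O)C(F)(F)F)C(=O)c1coc2cc(OC)c(OC)cc12 | intermediate
11 | methyl 3-diazo-4-(5,6-dimethoxy-1-benzofuran-3-yl)-4-oxobutanoate | COC(=O)CC(=[N+]=[N-])C(=O)c1coc2cc(OC)c(OC)cc12 | intermediate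
12 | ethyl benzoate | CCOC(=O)c1ccccc1 | starting material
13 | lithium 2,2-dibromo-1-phenylethenolate | [Li+].[O-]C(=C(Br)Br)c1ccccc1 | intermediate
14 | lithium 2-phenylethynolate | [Li+].[O-]C#Cc1ccccc1 | intermediate
15 | triisopropyl(phenylethynyloxy)silane | CC(C)[Si](OC#Cc1ccccc1)(C(C)C)C(C)C | intermediate
16 | methyl 3-(5,6-dimethoxy-1-benzofuran-3-yl)-4-oxobut-3-enoate (aryl(alkyl)ketene) | COC(=O)CC(=C=O)c1coc2cc(OC)c(OC)cc12 | intermediate
17 | methyl 2-[1-(5,6-dimethoxy-1-benzofuran-3-yl)-4-oxo-3-phenyl-2-(triisopropylsilyloxy)cyclobut-2-en-1-yl]acetate (racemic) | COC(=O)CC1(c2coc3cc(OC)c(OC)cc23)C(=O)C(c2ccccc2)=C1O[Si](C(C)C)(C(C)C)C(C)C | intermediate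
18 | methyl 3-(5,6-dimethoxy-1-benzofuran-3-yl)-6-oxo-5-phenyl-4-(triisopropylsilyloxy)hexa-3,5-dienoate (dienylketene, benzofuranyl cis to the ketene arm) | O=C=C(c1ccccc1)/C(O[Si](C(C)C)(C(C)C)C(C)C)=C(/CC(=O)OC)c1coc2cc(OC)c(OC)cc12 | intermediate
19 | methyl 2-[7,8-dimethoxy-4-oxo-3-phenyl-2-(triisopropylsilyloxy)-4,4a-dihydrodibenzofuran-1-yl]acetate (racemic keto tautomer) | COC(=O)CC1=C2c3cc(OC)c(OC)cc3OC2C(=O)C(c2ccccc2)=C1O[Si](C(C)C)(C(C)C)C(C)C | intermediate
20 | methyl 2-[4-hydroxy-7,8-dimethoxy-3-phenyl-2-(triisopropylsilyloxy)dibenzofuran-1-yl]acetate | COC(=O)Cc1c(O[Si](C(C)C)(C(C)C)C(C)C)c(-c2ccccc2)c(O)c2oc3cc(OC)c(OC)cc3c12 | intermediate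
21 | methyl 2-(2,4-dihydroxy-7,8-dimethoxy-3-phenyldibenzofuran-1-yl)acetate | COC(=O)Cc1c(O)c(-c2ccccc2)c(O)c2oc3cc(OC)c(OC)cc3c12 | intermediate
22 | 2-O-lactone of 2-(2,4-dihydroxy-7,8-dimethoxy-3-phenyldibenzofuran-1-yl)acetic acid (benzofuran-2(3H)-one fused at C1–C2, 4-OH free) | O=C1Cc2c(O1)c(-c1ccccc1)c(O)c1oc3cc(OC)c(OC)cc3c21 | intermediate
23 | 4-bromoanisole | COc1ccc(Br)cc1 | starting material
24 | 2-O-lactone of 2-(2,4-dihydroxy-7,8-dimethoxy-3-phenyldibenzofuran-1-yl)-2-(4-methoxyphenyl)acetic acid (racemic) | COc1ccc(cc1)C1C(=O)Oc2c(-c3ccccc3)c(O)c3oc4cc(OC)c(OC)cc4c3c21 | intermediate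
25 | tri-O-methyl ether of the target (7,8-dimethoxy, 4-methoxyphenyl quinone methide lactone) | O=C1OC2=C(c3ccccc3)C(=O)c3oc4cc(OC)c(OC)cc4c3C2=C1c1ccc(OC)cc1 | intermediate
26 | CNP0139113.0 (quinone methide lactone with C4=O, 3-phenyl, 7,8-dihydroxy and exocyclic C1=C(4-hydroxyphenyl) in the butenolide) | O=C1OC2=C(c3ccccc3)C(=O)c3oc4cc(O)c(O)cc4c3C2=C1c1ccc(O)cc1 | target

**Step count**

Total: 11 steps. Longest linear sequence: 10 steps (steps 1–5 and 7–11); step 6 is a one-step side branch.

**Steps most likely to fail, with fallbacks**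

Step 7. The acyl carbene may undergo 1,2-hydrogen shift to the aroylacrylate instead of Wolff rearrangement, or the disubstituted ketene may add too slowly to the alkyne. The fallback removes the hydrogens next to the carbene by installing the C1 side chain after the annulation. It sets out from acid chloride 6 and alkyne 15.
- Acid chloride 6 with Me3SiCHN2 (MeCN/THF, 0 °C) should give the terminal diazoketone 2-diazo-1-(5,6-dimethoxy-1-benzofuran-3-yl)ethan-1-one F1.
- Irradiation of this with 15 and heating as in step 7 should give 7,8-dimethoxy-3-phenyl-2-(triisopropylsilyloxy)dibenzofuran-4-ol F2, in which C1 carries hydrogen.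
- Bu4NF in THF should then give 7,8-dimethoxy-3-phenyldibenzofuran-2,4-diol F3.
- Acid-catalysed condensation with 4-methoxymandelic acid (TsOH·H2O, 1,4-dioxane, 80 °C) should alkylate C1, the only free position of ring C and ortho/para to both hydroxyls, to give 2-(2,4-dihydroxy-7,8-dimethoxy-3-phenyldibenzofuran-1-yl)-2-(4-methoxyphenyl)acetic acid F4.
- This acid should lactonise in the same flask, so the route is rejoined at 24 and steps 8 and 9 are not needed.

Step 9. The dianion (phenoxide plus enolate) may inhibit the catalyst, over-arylate, open the lactone or oxidise in air. The fallback forms the Cα–aryl bond on the open-chain ester with both phenols masked. It sets out from 20.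
- Silylation of the 4-hydroxyl (t-BuMe2SiOTf, 2,6-lutidine, CH2Cl2) should give methyl 2-[4-(tert-butyldimethylsilyloxy)-7,8-dimethoxy-3-phenyl-2-(triisopropylsilyloxy)dibenzofuran-1-yl]acetate F5.
- Ester enolate arylation with 4-bromoanisole 23 (Pd(dba)2, P(t-Bu)3, LiN(SiMe3)2, toluene, rt) should give methyl 2-[4-(tert-butyldimethylsilyloxy)-7,8-dimethoxy-3-phenyl-2-(triisopropylsilyloxy)dibenzofuran-1-yl]-2-(4-methoxyphenyl)acetate F6.
- Bu4NF/AcOH should remove both silyl groups to give methyl 2-(2,4-dihydroxy-7,8-dimethoxy-3-phenyldibenzofuran-1-yl)-2-(4-methoxyphenyl)acetate F7, which on warming with TsOH·H2O in toluene should lactonise, rejoining the route at 24.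

Step 11. The quinone methide lactone may be attacked or opened during Lewis-acid demethylation, or the ethers may be cleaved incompletely. The fallback reverses the order of deprotection and oxidation. It sets out from 24.
- BBr3 (CH2Cl2, −78 °C → rt) on the reduced lactone should give the 2-O-lactone of 2-(2,4,7,8-tetrahydroxy-3-phenyldibenzofuran-1-yl)-2-(4-hydroxyphenyl)acetic acid F8.
- One equivalent of DDQ at low temperature (or air in buffered methanol) should then take this to 26.
- Any o-quinone formed at the catechol is expected to pass its oxidation level to the benzofuranone ring by redox exchange, since the quinone methide with free catechol is the tautomer drawn for the target.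

**Further compounds**

F1 | step 7 | 2-diazo-1-(5,6-dimethoxy-1-benzofuran-3-yl)ethan-1-one | [N-]=[N+]=CC(=O)c1coc2cc(OC)c(OC)cc12
F2 | step 7 | 7,8-dimethoxy-3-phenyl-2-(triisopropylsilyloxy)dibenzofuran-4-ol | CC(C)[Si](Oc1cc2c3cc(OC)c(OC)cc3oc2c(O)c1-c1ccccc1)(C(C)C)C(C)C
F3 | step 7 | 7,8-dimethoxy-3-phenyldibenzofuran-2,4-diol | Oc1cc2c3cc(OC)c(OC)cc3oc2c(O)c1-c1ccccc1
F4 | step 7 | 2-(2,4-dihydroxy-7,8-dimethoxy-3-phenyldibenzofuran-1-yl)-2-(4-methoxyphenyl)acetic acid (racemic) | OC(=O)C(c1ccc(OC)cc1)c1c(O)c(-c2ccccc2)c(O)c2oc3cc(OC)c(OC)cc3c12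
F5 | step 9 | methyl 2-[4-(tert-butyldimethylsilyloxy)-7,8-dimethoxy-3-phenyl-2-(triisopropylsilyloxy)dibenzofuran-1-yl]acetate | COC(=O)Cc1c(O[Si](C(C)C)(C(C)C)C(C)C)c(-c2ccccc2)c(O[Si](C)(C)C(C)(C)C)c2oc3cc(OC)c(OC)cc3c12
F6 | step 9 | methyl 2-[4-(tert-butyldimethylsilyloxy)-7,8-dimethoxy-3-phenyl-2-(triisopropylsilyloxy)dibenzofuran-1-yl]-2-(4-methoxyphenyl)acetate (racemic) | COC(=O)C(c1ccc(OC)cc1)c1c(O[Si](C(C)C)(C(C)C)C(C)C)c(-c2ccccc2)c(O[Si](C)(C)C(C)(C)C)c2oc3cc(OC)c(OC)cc3c12
F7 | step 9 | methyl 2-(2,4-dihydroxy-7,8-dimethoxy-3-phenyldibenzofuran-1-yl)-2-(4-methoxyphenyl)acetate (racemic) | COC(=O)C(c1ccc(OC)cc1)c1c(O)c(-c2ccccc2)c(O)c2oc3cc(OC)c(OC)cc3c12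
F8 | step 11 | 2-O-lactone of 2-(2,4,7,8-tetrahydroxy-3-phenyldibenzofuran-1-yl)-2-(4-hydroxyphenyl)acetic acid (racemic) | Oc1ccc(cc1)C1C(=O)Oc2c(-c3ccccc3)c(O)c3oc4cc(O)c(O)cc4c3c21
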